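## Retrosynthetic overview

1. Last disconnection: the aryl ether C–O bond (Mitsunobu reaction on a primary alcohol); the coumarin rings are bought intact.
2. Key disconnection: the cyclohexanone C2–C3 bond (CMe2 carbon to the side-chain-bearing CH). It is made by attack of the ketone enolate carbon on a chiral oxirane that serves as the reversed-polarity (a2, enolonium-type) partner. Two carbons of donor parity are joined, which creates the 1,4-keto-alcohol, the quaternary carbon and both ring stereocenters in one step.
3. The epoxy ketone comes from Shi epoxidation of an (E)-trisubstituted alkenyl isopropyl ketone, which comes from enolate C-alkylation of an allylic bromide.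
4. The allylic bromide comes from a chiral-pool terpene alcohol that already carries the side-chain carbinol stereocenter (hydroboration, acetonide, allylic oxidation, Appel reaction).
5. Ring order: 1,3-dioxane (protecting ring), then oxirane, then the cyclohexanone (key step); the dioxane is then removed and the coumarin unit attached.

Assumption: commercial (R)-(−)-linalool 1 of at least 95% ee is used, and the L-fructose-derived enantiomer of the Shi ketone (made from L-sorbose) is available as catalyst.

## Route

Step 1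
Reactants: 1 (R)-(−)-linalool [(3R)-3,7-dimethylocta-1,6-dien-3-ol]
Product: 3 (3R)-3,7-dimethyloct-6-ene-1,3-diol, via B-alkyl-9-BBN adduct 2 (not isolated)
Conditions: 9-BBN (2.2 equiv), THF, 0 °C to rt; then NaOH, H2O2, H2O, 0 °C to rt
Reagents that add atoms: hydrogen peroxide, OO
Why: Anti-Markovnikov hydroboration–oxidation: the bulky dialkylborane adds to the monosubstituted vinyl group far faster than to the trisubstituted alkene, and the tertiary carbinol stereocenter of 1 is carried through untouched.

Step 2
Reactants: 3 (3R)-3,7-dimethyloct-6-ene-1,3-diol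
Product: 4 (4R)-2,2,4-trimethyl-4-(4-methylpent-3-en-1-yl)-1,3-dioxane
Conditions: 2,2-dimethoxypropane, pyridinium p-toluenesulfonate (cat.), CH2Cl2, rt
Reagents that add atoms: 2,2-dimethoxypropane, COC(C)(C)OC
Why: Acid-catalysed acetal exchange (acetonide formation) closes a six-membered 1,3-dioxane over both hydroxyls, masking the tertiary hydroxyl that would otherwise open the later oxirane to a tetrahydrofuran and the primary hydroxyl that is needed last.

Step 3
Reactants: 4 (4R)-2,2,4-trimethyl-4-(4-methylpent-3-en-1-yl)-1,3-dioxane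
Product: 5 (2E)-2-methyl-5-[(4R)-2,2,4-trimethyl-1,3-dioxan-4-yl]pent-2-en-1-ol
Conditions: SeO2 (cat.), t-BuOOH, CH2Cl2, 0 °C to rt
Reagents that add atoms: tert-butyl hydroperoxide, CC(C)(C)OO
Why: Riley-type allylic oxidation under Sharpless catalytic conditions (ene reaction, then [2,3]-sigmatropic shift) hydroxylates the (E)-methyl of the gem-dimethyl alkene selectively, which fixes the E geometry needed for the later epoxide.

Step 4
Reactants: 5 (2E)-2-methyl-5-[(4R)-2,2,4-trimethyl-1,3-dioxan-4-yl]pent-2-en-1-ol
Product: 6 (4R)-4-[(3E)-5-bromo-4-methylpent-3-en-1-yl]-2,2,4-trimethyl-1,3-dioxane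
Conditions: CBr4, PPh3, CH2Cl2, 0 °C
Reagents that add atoms: carbon tetrabromide, BrC(Br)(Br)Br
Why: Appel reaction: SN2 displacement of the alkoxyphosphonium by bromide under neutral conditions keeps the alkene geometry and the acetonide intact.

Step 5
Reactants: 6 (4R)-4-[(3E)-5-bromo-4-methylpent-3-en-1-yl]-2,2,4-trimethyl-1,3-dioxane; 7 3-methylbutan-2-one
Product: 9 (6E)-2,6-dimethyl-9-[(4R)-2,2,4-trimethyl-1,3-dioxan-4-yl]non-6-en-3-one, via lithium 3-methylbut-1-en-2-olate 8 (not isolated)
Conditions: 7 (3 equiv), LiN(i-Pr)2 (3 equiv), THF, −78 °C; then 6, −78 to −20 °C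
Reagents that add atoms: none
Why: Kinetic deprotonation of 7 occurs at the methyl group, and SN2 C-alkylation of the resulting enolate by the reactive primary allylic bromide (enolate in excess to suppress dialkylation) builds the isopropyl ketone without touching the alkene geometry.

Step 6
Reactants: 9 (6E)-2,6-dimethyl-9-[(4R)-2,2,4-trimethyl-1,3-dioxan-4-yl]non-6-en-3-one
Product: 10 2-methyl-5-{(2S,3S)-2-methyl-3-[2-((4R)-2,2,4-trimethyl-1,3-dioxan-4-yl)ethyl]oxiran-2-yl}pentan-3-one
Conditions: 1,2:4,5-di-O-isopropylidene-β-L-erythro-2,3-hexodiulo-2,6-pyranose (0.3 equiv), KHSO5 (as 2KHSO5·KHSO4·K2SO4), K2CO3, Bu4NHSO4 (cat.), MeCN/CH2(OMe)2/aqueous Na2B4O7 buffer, pH 10.5, 0 °C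
Reagents that add atoms: potassium peroxymonosulfate, [K+].[O-]S(=O)(=O)OO
Why: Shi asymmetric epoxidation: the chiral dioxirane formed in situ delivers oxygen through a spiro transition state, and the L-fructose-derived ketone (mirror image of the usual D-fructose catalyst, which gives R,R epoxides from E-trisubstituted alkenes) gives the (2S,3S)-oxirane, which fixes the absolute configuration of both future ring stereocenters.

Step 7
Reactants: 10 2-methyl-5-{(2S,3S)-2-methyl-3-[2-((4R)-2,2,4-trimethyl-1,3-dioxan-4-yl)ethyl]oxiran-2-yl}pentan-3-one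
Product: 12 (3S,4S)-3-[(3R)-3,5-dihydroxy-3-methylpentyl]-4-hydroxy-2,2,4-trimethylcyclohexan-1-one, via acetonide ketone 11 (not isolated)
Conditions: KOt-Bu (2 equiv), t-BuOH, 0.02 M, 70 °C; then AcOH/H2O (4:1), 45 °C
Reagents that add atoms: none
Why: Proposed new method: under equilibrating conditions both enolates of the isopropyl ketone form reversibly, but only the tetrasubstituted enolate carbon can reach the secondary oxirane carbon through a six-membered transition state (every alternative needs SN2 at the fully substituted oxirane carbon or a three- or four-membered ring), so C–C bond formation with inversion at the CH carbon and retention at the carbinol carbon gives the quaternary CMe2 centre and the trans hydroxyl/side-chain relationship, i.e. the (3S,4S) ring, in one operation; the oxirane acts as an a2 acceptor (an enolonium equivalent at the alcohol oxidation level) that joins two carbons of donor parity to give the 1,4-keto-alcohol; the closest known reaction type is the Stork epoxynitrile cyclization and base-mediated epoxy-ketone cyclization (intramolecular enolate alkylation by an epoxide), after which aqueous acetic acid hydrolyses the acetonide.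

Step 8
Reactants: 12 (3S,4S)-3-[(3R)-3,5-dihydroxy-3-methylpentyl]-4-hydroxy-2,2,4-trimethylcyclohexan-1-one; 13 umbelliferone (7-hydroxy-2H-chromen-2-one)
Product: 14 7-{[(3R)-3-hydroxy-5-[(1S,2S)-2-hydroxy-2,6,6-trimethyl-5-oxocyclohexyl]-3-methylpentyl]oxy}-2H-chromen-2-one (CNP0414652.2)
Conditions: PPh3, diisopropyl azodicarboxylate, THF, 0 °C to rt
Reagents that add atoms: none
Why: Mitsunobu etherification: only the primary hydroxyl forms an alkoxyphosphonium that the acidic phenol (pKa about 7.8) can displace, the two tertiary alcohols and the ketone are inert, and no stereocenter is involved.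

## Compound list

1 | (R)-(−)-linalool, (3R)-3,7-dimethylocta-1,6-dien-3-ol | C=C[C@](C)(O)CCC=C(C)C | starting material
2 | 9-[(3S)-3-hydroxy-3,7-dimethyloct-6-en-1-yl]-9-borabicyclo[3.3.1]nonane (same spatial arrangement as in 1; the descriptor changes only because boron ranks below carbon) | CC(C)=CCC[C@@](C)(O)CCB1C2CCCC1CCC2 | intermediate
3 | (3R)-3,7-dimethyloct-6-ene-1,3-diol | CC(C)=CCC[C@@](C)(O)CCO | intermediate
4 | (4R)-2,2,4-trimethyl-4-(4-methylpent-3-en-1-yl)-1,3-dioxane | CC(C)=CCC[C@]1(C)CCOC(C)(C)O1 | intermediate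
5 | (2E)-2-methyl-5-[(4R)-2,2,4-trimethyl-1,3-dioxan-4-yl]pent-2-en-1-ol | OC/C(C)=C/CC[C@]1(C)CCOC(C)(C)O1 | intermediate
6 | (4R)-4-[(3E)-5-bromo-4-methylpent-3-en-1-yl]-2,2,4-trimethyl-1,3-dioxane | BrC/C(C)=C/CC[C@]1(C)CCOC(C)(C)O1 | intermediate
7 | 3-methylbutan-2-one | CC(C)C(C)=O | starting material
8 | lithium 3-methylbut-1-en-2-olate | C=C([O-])C(C)C.[Li+] | intermediate
9 | (6E)-2,6-dimethyl-9-[(4R)-2,2,4-trimethyl-1,3-dioxan-4-yl]non-6-en-3-one | CC(C)C(=O)CC/C(C)=C/CC[C@]1(C)CCOC(C)(C)O1 | intermediate
10 | 2-methyl-5-{(2S,3S)-2-methyl-3-[2-((4R)-2,2,4-trimethyl-1,3-dioxan-4-yl)ethyl]oxiran-2-yl}pentan-3-one | CC(C)C(=O)CC[C@]1(C)O[C@H]1CC[C@]2(C)CCOC(C)(C)O2 | intermediate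
11 | (3S,4S)-4-hydroxy-2,2,4-trimethyl-3-{2-[(4R)-2,2,4-trimethyl-1,3-dioxan-4-yl]ethyl}cyclohexan-1-one | CC1(C)C(=O)CC[C@](C)(O)[C@H]1CC[C@]2(C)CCOC(C)(C)O2 | intermediate
12 | (3S,4S)-3-[(3R)-3,5-dihydroxy-3-methylpentyl]-4-hydroxy-2,2,4-trimethylcyclohexan-1-one | CC1(C)C(=O)CC[C@](C)(O)[C@H]1CC[C@@](C)(O)CCO | intermediate
13 | umbelliferone, 7-hydroxy-2H-chromen-2-one | Oc1ccc2ccc(=O)oc2c1 | starting material
14 | 7-{[(3R)-3-hydroxy-5-[(1S,2S)-2-hydroxy-2,6,6-trimethyl-5-oxocyclohexyl]-3-methylpentyl]oxy}-2H-chromen-2-one (CNP0414652.2) | CC1(C)C(=O)CC[C@](C)(O)[C@H]1CC[C@@](C)(O)CCOc1ccc2ccc(=O)oc2c1 | target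

## Step count and risks

Total steps: 8. Longest linear sequence: 8 steps (1 to 14); 7 and 13 are purchased.

Most likely to fail, first: step 7. The less substituted enolate could close a cyclopropane at the tertiary oxirane carbon, the enolate oxygen could attack instead of carbon to give a cyclic enol ether, or the hindered C–C bond formation could simply be too slow. The fallback replaces deprotonation by reductive, regiospecific enolate generation. It sets out from bromide 6, which is alkylated by the dianion of 3-hydroxy-3-methylbutan-2-one (LiN(i-Pr)2, 2.1 equiv, THF, −78 °C) to give the tertiary α-hydroxy ketone F1. Acetylation (Ac2O, 4-dimethylaminopyridine, Et3N) gives the α-acetoxy ketone F2, and epoxidation exactly as in step 6 gives the epoxy acetate F3. Treatment of F3 with SmI2 and hexamethylphosphoramide in THF (−78 °C to rt) cleaves the C–OAc bond and can give only the tetrasubstituted samarium enolate, under aprotic, non-equilibrating conditions; this carbon-reactive enolate closes onto the oxirane and the sequence comes back to the route at 11, which is hydrolysed to 12 as in step 7.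

Second: step 5. The monoalkylated ketone can transfer a proton to unreacted enolate and be alkylated again, and excess base can degrade the allylic bromide. The fallback uses a stabilised, cleanly mono-alkylated nucleophile. It sets out from 6, which is alkylated by the potassium enolate of methyl 4-methyl-3-oxopentanoate (K2CO3, acetone, reflux) to give the β-keto ester F4 as a mixture of epimers at the new CH. Krapcho dealkoxycarbonylation (LiCl, wet DMSO, 140 °C) then comes back to the route at 9.

Third: step 6. Facial selectivity may be incomplete (giving a diastereomer that must be separated), the required catalyst enantiomer is the less accessible one, and KHSO5 can over-oxidise the ketone. The fallback moves the epoxidation to the allylic alcohol stage, where a cheap natural tartrate controls it. It sets out from 5: Sharpless asymmetric epoxidation (Ti(Oi-Pr)4, L-(+)-diethyl tartrate, t-BuOOH, 4 Å molecular sieves, CH2Cl2, −20 °C) gives the (2S,3S)-epoxy alcohol F5. Conversion to the epoxy triflate F6 (Tf2O, 2,6-lutidine, CH2Cl2, −78 °C) and C-alkylation of enolate 8 by F6 in THF at −78 °C comes back to the route at 10.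

## Further compounds

F1 | step 7 | (6E)-2-hydroxy-2,6-dimethyl-9-[(4R)-2,2,4-trimethyl-1,3-dioxan-4-yl]non-6-en-3-one | CC(C)(O)C(=O)CC/C(C)=C/CC[C@]1(C)CCOC(C)(C)O1
F2 | step 7 | (6E)-2,6-dimethyl-3-oxo-9-[(4R)-2,2,4-trimethyl-1,3-dioxan-4-yl]non-6-en-2-yl acetate | CC(=O)OC(C)(C)C(=O)CC/C(C)=C/CC[C@]1(C)CCOC(C)(C)O1
F3 | step 7 | 2-methyl-5-{(2S,3S)-2-methyl-3-[2-((4R)-2,2,4-trimethyl-1,3-dioxan-4-yl)ethyl]oxiran-2-yl}-3-oxopentan-2-yl acetate | CC(=O)OC(C)(C)C(=O)CC[C@]1(C)O[C@H]1CC[C@]2(C)CCOC(C)(C)O2
F4 | step 5 | methyl (4E)-4-methyl-2-(2-methylpropanoyl)-7-[(4R)-2,2,4-trimethyl-1,3-dioxan-4-yl]hept-4-enoate | COC(=O)C(C/C(C)=C/CC[C@]1(C)CCOC(C)(C)O1)C(=O)C(C)C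
F5 | step 6 | {(2S,3S)-2-methyl-3-[2-((4R)-2,2,4-trimethyl-1,3-dioxan-4-yl)ethyl]oxiran-2-yl}methanol | OC[C@]1(C)O[C@H]1CC[C@]2(C)CCOC(C)(C)O2
F6 | step 6 | {(2S,3S)-2-methyl-3-[2-((4R)-2,2,4-trimethyl-1,3-dioxan-4-yl)ethyl]oxiran-2-yl}methyl trifluoromethanesulfonate | FC(F)(F)S(=O)(=O)OC[C@]1(C)O[C@H]1CC[C@]2(C)CCOC(C)(C)O2
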